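The route rests on tracing both prenyl side chains back to allyl groups that are delivered to carbon from oxygen: the C6–C and C8–C bonds of ring A are disconnected to O5- and O7-allyl ethers. C6 and C8 are the only unsubstituted carbons of ring A, and each lies ortho to O5 or O7, so one Eu(fod)3-promoted double aromatic Claisen rearrangement forms both bonds while leaving C2 untouched. The precursor is the (2S)-5,7-bis(allyloxy)flavanone with ring B masked as a bis-MOM ether, assembled by chalcone condensation and asymmetric oxa-Michael closure. Acidic MOM removal precedes a double cross-metathesis, so no prenyl group ever meets acid.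

Key step: step 5

Assumption: the quinidine-derived thiourea is taken to be the pseudo-enantiomer that closes the ring to the 2S flavanone; if a trial run shows the opposite sense, the quinine-derived pseudo-enantiomer replaces it and nothing else changes.

Step 1
Reactants: 1 2,4,6-trihydroxyacetophenone; 2 allyl bromide
Product: 3 1-[2,4-bis(allyloxy)-6-hydroxyphenyl]ethanone
Conditions: allyl bromide (2.1 equiv), K2CO3 (2.2 equiv), acetone, reflux
Reagents that add atoms: allyl bromide 2, C=CCBr
Why: Williamson ether synthesis: K2CO3 in acetone ionises the two more acidic phenols (para and one ortho to the acetyl group), which are O-allylated, while the remaining ortho hydroxyl is held in a hydrogen bond to the carbonyl and stays free, and the mild base in an aprotic solvent should keep C-allylation of the phloroglucinol ring minor.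

Step 2
Reactants: 4 3,5-dihydroxybenzaldehyde
Product: 5 3,5-bis(methoxymethoxy)benzaldehyde
Conditions: MOMCl (2.5 equiv), K2CO3, acetone, 0 °C to rt
Reagents that add atoms: chloromethyl methyl ether (MOMCl), COCCl
Why: Williamson-type O-alkylation of both phenoxides with MOMCl gives MOM acetals that are inert to the hydroxide of step 3 and should survive the Lewis acid and heat of step 5, and that are cleaved by dilute acid in step 6.

Step 3
Reactants: 3 1-[2,4-bis(allyloxy)-6-hydroxyphenyl]ethanone; 5 3,5-bis(methoxymethoxy)benzaldehyde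
Product: 6 (E)-1-[2,4-bis(allyloxy)-6-hydroxyphenyl]-3-[3,5-bis(methoxymethoxy)phenyl]prop-2-en-1-one
Conditions: KOH (50% aq., excess), EtOH, 0 °C to rt; then AcOH to pH 6
Reagents that add atoms: none
Why: Claisen–Schmidt condensation: the enolate of 3 adds to the non-enolisable aldehyde 5 and E1cB loss of hydroxide gives the conjugated E-enone, whose phenoxide form under excess KOH resists premature ring closure, while allyl and MOM ethers are untouched by base.

Step 4
Reactants: 6 (E)-1-[2,4-bis(allyloxy)-6-hydroxyphenyl]-3-[3,5-bis(methoxymethoxy)phenyl]prop-2-en-1-one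
Product: 7 (2S)-5,7-bis(allyloxy)-2-[3,5-bis(methoxymethoxy)phenyl]chroman-4-one
Conditions: thiourea from 9-amino-9-deoxy-epi-quinidine and 3,5-bis(trifluoromethyl)phenyl isothiocyanate (10 mol%), toluene, rt
Reagents that add atoms: none
Why: Asymmetric intramolecular oxa-Michael addition (6-endo-trig) under bifunctional catalysis: the quinuclidine nitrogen engages the 2'-phenol as a general base while the thiourea hydrogen-bonds the enone carbonyl, so oxygen attacks one face of the β-carbon inside the chiral pocket and C2 is set as S by the catalyst, the 6'-allyloxy group making ring closure thermodynamically favourable by twisting the chalcone.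

Step 5
Reactants: 7 (2S)-5,7-bis(allyloxy)-2-[3,5-bis(methoxymethoxy)phenyl]chroman-4-one
Product: 11 (2S)-6,8-diallyl-5,7-dihydroxy-2-[3,5-bis(methoxymethoxy)phenyl]chroman-4-one, via C6-allyl ortho-dienone 8 (not isolated), via 6-allyl-7-allyloxy-5-hydroxyflavanone 9 (not isolated), via C8-allyl ortho-dienone 10 (not isolated)
Conditions: Eu(fod)3 (15 mol%), PhCl, 90 °C then 150 °C, sealed tube, Ar
Reagents that add atoms: none
Why: Eu(fod)3, the tris(6,6,7,7,8,8,8-heptafluoro-2,2-dimethyloctane-3,5-dionato) complex of trivalent europium, should bind the C4 carbonyl and O5 as a chelate, polarise the O5–allyl bond and so let that ether undergo a concerted suprafacial [3,3] shift through a chair-like transition state to C6, giving dienone 8, which tautomerises to the chelated phenol 9. On further heating the 7-O-allyl group of 9 follows the same aromatic Claisen pathway to C8, its only open ortho position, and dienone 10 enolises to 11. The closest known reaction type is the thermal or Eu(fod)3-catalysed Claisen and Claisen–Cope rearrangement of 5-O-allyl and 7-O-allyl flavonoids. No ring is closed and no lasting stereocentre is created, since the sp3 carbons of 8 and 10 are erased on rearomatisation. The selectivity needed is regiochemical and is built into ring A: C4a and C8a are ring-fusion carbons, so only C6 and C8 can accept an allyl group, and if the shifts occurred in the other order a Claisen–Cope relay from O5 through C6 to C8 would end at the same 6,8-diallyl pattern. The 2S centre must merely survive, which the neutral, base-free, aprotic medium and the lowest workable temperature are chosen to ensure against retro-oxa-Michael opening of ring C; plain allyl groups also cannot give the inverted 1,1-dimethylallyl isomers that prenyl ethers would.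

Step 6
Reactants: 11 (2S)-6,8-diallyl-5,7-dihydroxy-2-[3,5-bis(methoxymethoxy)phenyl]chroman-4-one
Product: 12 (2S)-6,8-diallyl-2-(3,5-dihydroxyphenyl)-5,7-dihydroxychroman-4-one
Conditions: 3 M aq HCl, MeOH, 50 °C
Reagents that add atoms: none
Why: Acid-catalysed acetal exchange with methanol (MOM cleavage) frees both ring B phenols at a stage where the side chains are terminal allyl groups, which do not ionise or cyclise onto the neighbouring phenols under dilute acid as prenyl groups would, and such mild acid is not expected to open ring C or disturb C2.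

Step 7
Reactants: 12 (2S)-6,8-diallyl-2-(3,5-dihydroxyphenyl)-5,7-dihydroxychroman-4-one; 13 2-methyl-2-butene
Product: 14 (2S)-2-(3,5-dihydroxyphenyl)-5,7-dihydroxy-6,8-bis(3-methylbut-2-en-1-yl)chroman-4-one
Conditions: second-generation Grubbs catalyst RuCl2(=CHPh)(H2IMes)(PCy3) (10 mol%), 2-methyl-2-butene/CH2Cl2 (1:1), 40 °C, sealed tube
Reagents that add atoms: 2-methyl-2-butene 13, CC=C(C)C
Why: Olefin cross-metathesis with a large excess of the trisubstituted partner replaces each terminal CH2 by C(CH3)2 with loss of propene, the ruthenium carbene tolerates free phenols, and the trisubstituted prenyl olefins formed do not re-enter the catalytic cycle, so both side chains should converge on the prenyl stage without touching C2.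

Compound list
1 | 2,4,6-trihydroxyacetophenone | CC(=O)c1c(O)cc(O)cc1O | starting material
2 | allyl bromide | C=CCBr | starting material
3 | 1-[2,4-bis(allyloxy)-6-hydroxyphenyl]ethanone | CC(=O)c1c(O)cc(OCC=C)cc1OCC=C | intermediate
4 | 3,5-dihydroxybenzaldehyde | O=Cc1cc(O)cc(O)c1 | starting material
5 | 3,5-bis(methoxymethoxy)benzaldehyde | O=Cc1cc(OCOC)cc(OCOC)c1 | intermediate
6 | (E)-1-[2,4-bis(allyloxy)-6-hydroxyphenyl]-3-[3,5-bis(methoxymethoxy)phenyl]prop-2-en-1-one | C=CCOc1cc(O)c(C(=O)/C=C/c2cc(OCOC)cc(OCOC)c2)c(OCC=C)c1 | intermediate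
7 | (2S)-5,7-bis(allyloxy)-2-[3,5-bis(methoxymethoxy)phenyl]chroman-4-one | c1c(OCC=C)cc2c(c1OCC=C)C(=O)C[C@@H](c1cc(OCOC)cc(OCOC)c1)O2 | intermediate
8 | (2S)-6-allyl-7-(allyloxy)-2-[3,5-bis(methoxymethoxy)phenyl]-2,3-dihydro-4H-chromene-4,5(6H)-dione (C6-allyl ortho-dienone, both C6 epimers; not isolated) | O=C1C(CC=C)C(OCC=C)=CC2=C1C(=O)C[C@@H](c1cc(OCOC)cc(OCOC)c1)O2 | intermediate
9 | (2S)-6-allyl-7-(allyloxy)-5-hydroxy-2-[3,5-bis(methoxymethoxy)phenyl]chroman-4-one (not isolated) | C=CCc1c(OCC=C)cc2c(c1O)C(=O)C[C@@H](c1cc(OCOC)cc(OCOC)c1)O2 | intermediate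
10 | (2S)-6,8-diallyl-5-hydroxy-2-[3,5-bis(methoxymethoxy)phenyl]-2,3-dihydro-4H-chromene-4,7(8H)-dione (C8-allyl ortho-dienone, both C8 epimers; not isolated) | C=CCC1C(=O)C(CC=C)=C(O)C2=C1O[C@H](c1cc(OCOC)cc(OCOC)c1)CC2=O | intermediate
11 | (2S)-6,8-diallyl-5,7-dihydroxy-2-[3,5-bis(methoxymethoxy)phenyl]chroman-4-one | C=CCc1c(O)c(CC=C)c2c(c1O)C(=O)C[C@@H](c1cc(OCOC)cc(OCOC)c1)O2 | intermediate
12 | (2S)-6,8-diallyl-2-(3,5-dihydroxyphenyl)-5,7-dihydroxychroman-4-one | C=CCc1c(O)c(CC=C)c2c(c1O)C(=O)C[C@@H](c1cc(O)cc(O)c1)O2 | intermediate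
13 | 2-methyl-2-butene | CC=C(C)C | starting material
14 | (2S)-2-(3,5-dihydroxyphenyl)-5,7-dihydroxy-6,8-bis(3-methylbut-2-en-1-yl)chroman-4-one (CID26213315) | CC(C)=CCc1c(O)c(CC=C(C)C)c2c(c1O)C(=O)C[C@@H](c1cc(O)cc(O)c1)O2 | target

Total step count: 7 (steps 1 and 2 are run in parallel).
Longest linear sequence: 6 steps (steps 1, 3, 4, 5, 6 and 7, from 1 to 14).

Steps most likely to fail

Step 5 (key step). The second shift, from O7, has no chelation assistance and may stall after the first. Alternatively, the heat it needs may let ring C open and reclose by a retro-oxa-Michael/oxa-Michael sequence, so that C2 loses configuration. The fallback moves the rearrangement ahead of the stereocentre. Setting out from 3, a thermal double aromatic Claisen rearrangement (N,N-diethylaniline, 200 °C) should give 1-(3,5-diallyl-2,4,6-trihydroxyphenyl)ethanone F1. MOMCl and K2CO3 in acetone then protect two of its phenols to give 1-[3,5-diallyl-2-hydroxy-4,6-bis(methoxymethoxy)phenyl]ethanone F2. Claisen–Schmidt condensation with 5 (KOH, EtOH) gives (E)-1-[3,5-diallyl-2-hydroxy-4,6-bis(methoxymethoxy)phenyl]-3-[3,5-bis(methoxymethoxy)phenyl]prop-2-en-1-one F3. The thiourea-catalysed oxa-Michael closure used in step 4 then gives (2S)-6,8-diallyl-5,7-bis(methoxymethoxy)-2-[3,5-bis(methoxymethoxy)phenyl]chroman-4-one F4. Finally 3 M HCl in MeOH removes all four MOM groups, and the route is rejoined at 12.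

Step 4. Facial selectivity may be poor, or turnover slow, because the chalcone offers the thiourea only one carbonyl and its phenol is tied up in a hydrogen bond to that carbonyl. The fallback sets out from 6: NaOAc in refluxing EtOH closes the ring without stereocontrol to racemic 5,7-bis(allyloxy)-2-[3,5-bis(methoxymethoxy)phenyl]chroman-4-one F5. This is resolved kinetically by asymmetric transfer hydrogenation (RuCl[(R,R)-TsDPEN](p-cymene), HCO2H/Et3N, EtOAc, rt, stopped a little past half conversion). By the usual facial preference of this catalyst for aryl ketones, the 2R ketone should be reduced faster, to (2R,4R)-5,7-bis(allyloxy)-2-[3,5-bis(methoxymethoxy)phenyl]chroman-4-ol F6. The unreduced 2S ketone, separated by chromatography, is 7, at most half of the material.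

Step 7. Exchange may be incomplete at one of the two allyl groups, a ruthenium hydride may move a double bond into conjugation with ring A, or the tetraphenol may dissolve poorly in the metathesis medium. The fallback reverses the order of the last two operations. Setting out from 11, the same cross-metathesis on the MOM-protected, more soluble substrate gives (2S)-5,7-dihydroxy-6,8-bis(3-methylbut-2-en-1-yl)-2-[3,5-bis(methoxymethoxy)phenyl]chroman-4-one F7. Brief treatment with dilute HCl in MeOH at rt, stopped before the prenylphenols cyclise to chromans, then arrives at 14.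

Further compounds
F1 | step 5 | 1-(3,5-diallyl-2,4,6-trihydroxyphenyl)ethanone | CC(=O)c1c(O)c(CC=C)c(O)c(CC=C)c1O
F2 | step 5 | 1-[3,5-diallyl-2-hydroxy-4,6-bis(methoxymethoxy)phenyl]ethanone | CC(=O)c1c(O)c(CC=C)c(OCOC)c(CC=C)c1OCOC
F3 | step 5 | (E)-1-[3,5-diallyl-2-hydroxy-4,6-bis(methoxymethoxy)phenyl]-3-[3,5-bis(methoxymethoxy)phenyl]prop-2-en-1-one | COCOc1c(CC=C)c(O)c(C(=O)/C=C/c2cc(OCOC)cc(OCOC)c2)c(OCOC)c1CC=C
F4 | step 5 | (2S)-6,8-diallyl-5,7-bis(methoxymethoxy)-2-[3,5-bis(methoxymethoxy)phenyl]chroman-4-one | C=CCc1c(OCOC)c(CC=C)c2c(c1OCOC)C(=O)C[C@@H](c1cc(OCOC)cc(OCOC)c1)O2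
F5 | step 4 | racemic 5,7-bis(allyloxy)-2-[3,5-bis(methoxymethoxy)phenyl]chroman-4-one | c1c(OCC=C)cc2c(c1OCC=C)C(=O)CC(c1cc(OCOC)cc(OCOC)c1)O2
F6 | step 4 | (2R,4R)-5,7-bis(allyloxy)-2-[3,5-bis(methoxymethoxy)phenyl]chroman-4-ol | C=CCOc1cc(OCC=C)c2c(c1)O[C@@H](c1cc(OCOC)cc(OCOC)c1)C[C@H]2O
F7 | step 7 | (2S)-5,7-dihydroxy-6,8-bis(3-methylbut-2-en-1-yl)-2-[3,5-bis(methoxymethoxy)phenyl]chroman-4-one | CC(C)=CCc1c(O)c(CC=C(C)C)c2c(c1O)C(=O)C[C@@H](c1cc(OCOC)cc(OCOC)c1)O2
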